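**Strategy.** The cage is traced back to an achiral benzoylphloroglucinol. In the cyclohexanone ring C1–C9–C5–C6–C7–C8 of the core (C1 benzoyl-bearing, C5 prenyl-bearing, C9 ketone), the C6–C7–C8 bridge spans the two α-carbons of C9=O, which are ring carbons of the phloroglucinol. A one-flask (3+3) alkylative dearomatization–annulation of methyl ether 9 with acetoxy enal 5 forms C5–C6 and C8–C1, sets the absolute configuration by phase-transfer catalysis and closes a temporary adamantane ring that locks C7 endo. Retro-aldol opening, extension of the C7 chain to prenyl and a biomimetic aerobic radical cascade then deliver the homoadamantane, the 1,2-dioxepane and the hydroperoxide.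

Key step: step 5

Remark: core carbons are numbered as in the bicyclo[3.3.1]nonane skeleton (C1 benzoyl bridgehead, C2/C4 carbonyls, C3 between them, C5 prenyl bridgehead, C6 CH2, C7 CH, C8 CMe2, C9 bridging ketone). Enols are drawn as one tautomer. The cinchonidinium catalyst is assumed to give the C5 sense shown; otherwise its cinchoninium pseudoenantiomer is used.

**Step 1**
Reactants: 1 acetone; 2 isopropenylmagnesium bromide
Product: 4 2,3-dimethylbut-3-en-2-yl acetate, via bromomagnesium alkoxide 3 (not isolated)
Conditions: THF, 0 °C; then Ac2O, DMAP (cat.), 0 → 23 °C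
Reagents that add atoms: acetic anhydride CC(=O)OC(C)=O
Why: Grignard 1,2-addition to the ketone followed by in situ DMAP-catalysed O-acylation of the tertiary alkoxide; no stereocentre is formed.

**Step 2**
Reactants: 4 2,3-dimethylbut-3-en-2-yl acetate
Product: 5 3-formyl-2-methylbut-3-en-2-yl acetate
Conditions: SeO2, 1,4-dioxane, 80 °C
Reagents that add atoms: selenium dioxide O=[Se]=O
Why: Riley allylic oxidation (ene reaction, 2,3-sigmatropic shift, then oxidation of the primary allylic alcohol) at the vinylic methyl group, the only position with allylic hydrogen, should give the 2-substituted acrolein; no stereocentre.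

**Step 3**
Reactants: 6 2,4,6-trihydroxybenzophenone
Product: 7 2,6-dihydroxy-4-methoxybenzophenone (cotoin)
Conditions: Me2SO4 (1 equiv), K2CO3, acetone, 23 °C
Reagents that add atoms: dimethyl sulfate COS(=O)(=O)OC
Why: Williamson O-methylation should take the 4-hydroxyl, which is para to the ketone, the most acidic and not hydrogen-bonded, while the 2- and 6-hydroxyls are chelated to the carbonyl.

**Step 4**
Reactants: 7 cotoin; 8 prenyl bromide
Product: 9 [2,6-dihydroxy-4-methoxy-3,5-bis(3-methylbut-2-en-1-yl)phenyl](phenyl)methanone
Conditions: prenyl bromide (2.2 equiv in all), 10% aq. KOH, 0 → 23 °C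
Reagents that add atoms: prenyl bromide (second equivalent) CC(C)=CCBr
Why: Twofold C-alkylation of the phloroglucinol-type phenoxide in water (Friedel–Crafts-like ortho C-prenylation, one prenyl bromide per free ring position) can only occur at the two unsubstituted ring carbons, water favouring C- over O-alkylation by solvating the phenoxide oxygens; no stereocentre is formed.

**Step 5**
Reactants: 9 O-methyl diprenyl benzophenone; 5 3-formyl-2-methylbut-3-en-2-yl acetate
Product: 11 adamantanol 5-benzoyl-10-hydroxy-6,6-dimethyl-1,3-bis(3-methylbut-2-en-1-yl)adamantane-2,4,9-trione, via dearomatised enal 10 (not isolated)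
Conditions: naphthalene-2,7-diyldimethylene-bridged bis(O-allylcinchonidinium) dibromide (20 mol%), CsOH·H2O, 4 Å MS, CH2Cl2, −50 °C; then conc. aq. HCl, THF, −50 → 23 °C
Reagents that add atoms: water O
Why: Under phase-transfer conditions the mirror-symmetric phenoxide of 9 attacks the CH2 terminus of 5 through a prenylated ring carbon (conjugate addition, then E1cB loss of acetate, an SN2′-type C-alkylation forming C5–C6) to give 10, and the basic phase stops there because the delocalised triketonate of 10 is too weak a nucleophile for the fully substituted β-carbon at −50 °C and the O-methylated C3–C4 unit is a vinylogous ester that cannot serve as an enolate; acid then lets the benzoyl-bearing enol carbon C1 add to the β,β-dimethyl enal (C8–C1) and the C3 enol ether carbon add to the aldehyde with hydrolytic loss of methanol. The closest known reaction type is the alkylative dearomatization–annulation of acylphloroglucinols with α-(acyloxyalkyl) enals, run under cinchona phase-transfer catalysis and completed by acid-mediated closure to adamantane cores. The cyclohexanone ring C1–C9–C5–C6–C7–C8 closes by a 6-endo-trig conjugate addition (both enal alkene carbons end in the ring), and the temporary ring C3–C4–C5–C6–C7–CH(OH) by a 6-exo-trig aldol addition. C5 is set by the chiral ammonium cation, which distinguishes the two enantiotopic faces of each prenylated carbon in the contact ion pair; C1, C3 and C7 then follow from the cage, since the bridge can span only one face and only the endo aldehyde can be trapped by the aldol (the exo epimer equilibrates through its enol), and the carbinol should adopt the orientation anti to the C8 methyl groups. The step needs C- over O-alkylation, attack through a prenylated and not the benzoylated carbon, and closure of the CMe2 terminus at C1 and not at C3; the first two follow from the usual behaviour of phloroglucinol phenoxides toward soft acceptors, the third from the 4-methoxy group and from the preference of the C3 enol ether for the harder protonated aldehyde.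

**Step 6**
Reactants: 11 adamantanol
Product: 14 bis(methyl carbonate) of the C7-endo 1-hydroxyallyl enol, via endo aldehyde 12 (not isolated), via allylic alcohol 13 (not isolated)
Conditions: CH2=CHMgBr (excess), CeCl3, THF, −78 → 0 °C; then ClCO2Me (excess), 0 → 23 °C
Reagents that add atoms: vinylmagnesium bromide C=C[Mg]Br; methyl chloroformate (2 equiv incorporated) COC(=O)Cl
Why: Retro-aldol fragmentation of the alkoxide (driven by formation of the C2–C3–C4 diketonate) unveils the C7-endo aldehyde, which the weakly basic organocerium reagent should capture before it can epimerise, and both oxyanions are then acylated; C7 keeps the endo configuration inherited from the cage and the new carbinol centre is removed in step 7.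

**Step 7**
Reactants: 14 bis(methyl carbonate)
Product: 15 C7-endo allyl enol methyl carbonate
Conditions: Pd(OAc)2 (5 mol%), PBu3 (20 mol%), HCO2H, Et3N, THF, 40 °C
Reagents that add atoms: none
Why: Formate reduction of an allylic carbonate (Tsuji–Trost ionisation by zerovalent palladium formed in situ, decarboxylation of the palladium formate and hydride delivery to the more substituted allyl terminus) should give the terminal alkene; the enol carbonate is not allylic, stays in place and keeps the diketone from attacking the π-allyl complex, and C7 is untouched.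

**Step 8**
Reactants: 15 allyl enol carbonate
Product: 17 (1S,5S,7S)-1-benzoyl-4-hydroxy-8,8-dimethyl-3,5,7-tris(3-methylbut-2-en-1-yl)bicyclo[3.3.1]non-3-ene-2,9-dione, via prenyl enol carbonate 16 (not isolated)
Conditions: 2-methyl-2-butene (excess), second-generation Hoveyda–Grubbs catalyst (10 mol%), CH2Cl2, 40 °C; then K2CO3, MeOH, 0 °C
Reagents that add atoms: 2-methyl-2-butene CC=C(C)C
Why: Olefin cross metathesis of the only monosubstituted alkene with a trisubstituted partner installs the isopropylidene terminus (exchange at the existing prenyl groups is degenerate), and mild methanolysis of the vinylogous carbonate frees the enol; no stereocentre is affected.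

**Step 9**
Reactants: 17 7-epi-nemorosone-type enol
Product: 18 target CNP0215795.1
Conditions: Mn(OAc)3·2H2O (20 mol%), O2 (1 atm), AcOH, 23 °C
Reagents that add atoms: dioxygen (2 equiv incorporated) O=O
Why: Biomimetic aerobic radical cascade (oxidative radical cyclization–peroxidation initiated by trivalent manganese): the C3 radical adds to the proximal carbon of the endo C7 prenyl group from the only accessible face, closing the homoadamantane and fixing C3, with the CMe2 radical turned away from the C8 methyl groups (sets the ring CH); O2 capture gives a tertiary peroxyl radical that closes the 1,2-dioxepane by 7-exo addition to the C3 prenyl alkene through a chair-like transition state with the developing 2-propyl radical pseudo-equatorial (sets the peroxide CH), and the new radical takes up a second O2 and a hydrogen atom from the enol of the next molecule to give the hydroperoxide and carry the chain.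

**Compound list**

1 | acetone | CC(C)=O | starting material
2 | isopropenylmagnesium bromide | CC(=C)[Mg]Br | starting material
3 | bromomagnesium 2,3-dimethylbut-3-en-2-olate | CC(=C)C(C)(C)O[Mg]Br | intermediate
4 | 2,3-dimethylbut-3-en-2-yl acetate | CC(=C)C(C)(C)OC(C)=O | intermediate
5 | 3-formyl-2-methylbut-3-en-2-yl acetate | CC(C)(OC(C)=O)C(=C)C=O | intermediate
6 | 2,4,6-trihydroxybenzophenone | O=C(c1ccccc1)c1c(O)cc(O)cc1O | starting material
7 | 2,6-dihydroxy-4-methoxybenzophenone (cotoin) | COc1cc(O)c(C(=O)c2ccccc2)c(O)c1 | intermediate
8 | prenyl bromide (1-bromo-3-methylbut-2-ene) | CC(C)=CCBr | starting material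
9 | [2,6-dihydroxy-4-methoxy-3,5-bis(3-methylbut-2-en-1-yl)phenyl](phenyl)methanone | COc1c(CC=C(C)C)c(O)c(C(=O)c2ccccc2)c(O)c1CC=C(C)C | intermediate
10 | dearomatised enal: 2-benzoyl-3-hydroxy-5-methoxy-4,6-diprenyl-6-(2-formyl-3-methylbut-2-enyl)cyclohexa-2,4-dienone, quaternary carbon as in the SMILES (it becomes C5) | CC(C)=CC[C@@]1(CC(C=O)=C(C)C)C(=O)C(C(=O)c2ccccc2)=C(O)C(CC=C(C)C)=C1OC | intermediate
11 | adamantanol: 5-benzoyl-10-hydroxy-6,6-dimethyl-1,3-bis(3-methylbut-2-en-1-yl)adamantane-2,4,9-trione, hydroxyl anti to the gem-dimethyl carbon | CC(C)=CC[C@]12C[C@@H]3[C@H](O)[C@](CC=C(C)C)(C1=O)C(=O)[C@](C(=O)c1ccccc1)(C2=O)C3(C)C | intermediate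
12 | endo aldehyde: 1-benzoyl-4-hydroxy-8,8-dimethyl-3,5-diprenyl-2,9-dioxobicyclo[3.3.1]non-3-ene-7-carbaldehyde, CHO on the face of the C2–C3–C4 bridge (formed as its enolate) | CC(C)=CC[C@]12C[C@H](C=O)C(C)(C)[C@@](C(=O)c3ccccc3)(C2=O)C(=O)C(CC=C(C)C)=C1O | intermediate
13 | allylic alcohol: C7-endo 1-hydroxyprop-2-enyl analogue of 12, carbinol centre uncontrolled | CC(C)=CC[C@]12C[C@H](C(O)C=C)C(C)(C)[C@@](C(=O)c3ccccc3)(C2=O)C(=O)C(CC=C(C)C)=C1O | intermediate
14 | bis(methyl carbonate) of 13 (allylic carbonate and C4 enol carbonate; the C2 enol carbonate regioisomer, if formed, converges) | CC(C)=CC[C@]12C[C@H](C(OC(=O)OC)C=C)C(C)(C)[C@@](C(=O)c3ccccc3)(C2=O)C(=O)C(CC=C(C)C)=C1OC(=O)OC | intermediate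
15 | C7-endo allyl compound as C4 enol methyl carbonate | CC(C)=CC[C@]12C[C@H](CC=C)C(C)(C)[C@@](C(=O)c3ccccc3)(C2=O)C(=O)C(CC=C(C)C)=C1OC(=O)OC | intermediate
16 | C7-endo prenyl compound as C4 enol methyl carbonate | CC(C)=CC[C@]12C[C@H](CC=C(C)C)C(C)(C)[C@@](C(=O)c3ccccc3)(C2=O)C(=O)C(CC=C(C)C)=C1OC(=O)OC | intermediate
17 | (1S,5S,7S)-1-benzoyl-4-hydroxy-8,8-dimethyl-3,5,7-tris(3-methylbut-2-en-1-yl)bicyclo[3.3.1]non-3-ene-2,9-dione (7-epi-nemorosone constitution, C7 prenyl endo) | CC(C)=CC[C@]12C[C@H](CC=C(C)C)C(C)(C)[C@@](C(=O)c3ccccc3)(C2=O)C(=O)C(CC=C(C)C)=C1O | intermediate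
18 | CNP0215795.1: homoadamantane trione with fused 1,2-dioxepane and 2-hydroperoxypropan-2-yl group | CC(C)=CC[C@]12C[C@@H]3C[C@@H]4C(C)(C)OO[C@H](C(C)(C)OO)C[C@@]4(C1=O)C(=O)[C@](C(=O)c1ccccc1)(C2=O)C3(C)C | target

**Total step count:** 9
**Longest linear sequence:** 7 steps (steps 3–9 from 6, or steps 1, 2, 5–9 from 1)

**Steps most likely to fail**

Step 9. The C3 radical may be captured by oxygen before it cyclises, the first peroxyl radical may be reduced before the seven-membered ring closes, or the 7-exo closure may show poor facial selectivity. The fallback sets out from 17 and separates carbon–carbon from carbon–oxygen bond formation. Oxidative radical cyclization with Mn(OAc)3·2H2O and Cu(OAc)2·H2O in degassed AcOH, terminated by copper-mediated oxidation of the tertiary radical, should give the isopropenyl homoadamantane trione F1. Mukaiyama–Isayama hydroperoxysilylation (Co(acac)2, Et3SiH, O2, 1,2-dichloroethane) then regenerates the tertiary radical by hydrogen-atom transfer to the 1,1-disubstituted alkene, now with no enol present. After oxygen capture, 7-exo closure and a second oxygen capture this should give the triethylsilyl peroxide F2. HF·pyridine in THF at 0 °C returns to the route at 18.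

Step 5. Enantiocontrol in the ion-pair alkylation of the O-methylated phenoxide may be lost, or alkylation may occur on oxygen. The fallback sets out from 9 and 5 and replaces catalytic desymmetrisation by a racemic two-stage annulation with classical resolution. LiHMDS in THF at 0 °C gives the racemic dearomatised enal F3, which is isolated; conc. HCl in THF closes it to the racemic adamantanol F4. Esterification with (S)-2-methoxy-2-phenylacetic acid (DCC, DMAP) and chromatographic separation of the diastereomers gives the (S)-O-methylmandelate of the required enantiomer F5 beside the (S)-O-methylmandelate of the antipode F6, which is discarded. Methanolysis of F5 (K2CO3, MeOH, 0 °C), followed by brief treatment with HCl in THF to re-close any retro-aldol material, returns to the route at 11.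

Step 7. Hydride may be delivered to the wrong allyl terminus, or ionisation in the crowded endo pocket may be slow enough that the enol carbonate is lost and the diketonate traps the π-allyl complex. The fallback sets out from 11 and avoids allyl–palladium chemistry by two Wittig reactions. Excess (methoxymethylene)triphenylphosphorane in THF (−78 → 0 °C) acts as base for the retro-aldol opening and traps the endo aldehyde as the methyl enol ether F7. Mild aqueous acid hydrolysis gives the homologous C7-endo acetaldehyde F8, and any internal aldol adduct of it re-opens under the next basic conditions. Isopropylidenetriphenylphosphorane in THF at 0 °C returns to the route at 17.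

**Further compounds**

F1 | step 9 | isopropenyl homoadamantane trione (C3–CH bond formed, CH bearing prop-1-en-2-yl anti to the gem-dimethyl carbon) | CC(C)=CC[C@]12C[C@@H]3C[C@H](C(C)=C)[C@](CC=C(C)C)(C1=O)C(=O)[C@](C(=O)c1ccccc1)(C2=O)C3(C)C
F2 | step 9 | O-triethylsilyl peroxide of 18 | CC(C)=CC[C@]12C[C@@H]3C[C@@H]4C(C)(C)OO[C@H](C(C)(C)OO[Si](CC)(CC)CC)C[C@@]4(C1=O)C(=O)[C@](C(=O)c1ccccc1)(C2=O)C3(C)C
F3 | step 5 | racemic dearomatised enal (racemate of 10) | CC(C)=CCC1(CC(C=O)=C(C)C)C(=O)C(C(=O)c2ccccc2)=C(O)C(CC=C(C)C)=C1OC
F4 | step 5 | racemic adamantanol (racemate of 11, relative configuration fixed by the cage) | CC(C)=CCC12CC3C(O)C(CC=C(C)C)(C1=O)C(=O)C(C(=O)c1ccccc1)(C2=O)C3(C)C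
F5 | step 5 | (S)-2-methoxy-2-phenylacetate of 11 | CC(C)=CC[C@]12C[C@@H]3[C@H](OC(=O)[C@@H](OC)c4ccccc4)[C@](CC=C(C)C)(C1=O)C(=O)[C@](C(=O)c1ccccc1)(C2=O)C3(C)C
F6 | step 5 | (S)-2-methoxy-2-phenylacetate of the enantiomer of 11 (discarded diastereomer) | CC(C)=CC[C@@]12C[C@H]3[C@@H](OC(=O)[C@@H](OC)c4ccccc4)[C@@](CC=C(C)C)(C1=O)C(=O)[C@@](C(=O)c1ccccc1)(C2=O)C3(C)C
F7 | step 7 | C7-endo 2-methoxyvinyl enol (E/Z mixture) | CC(C)=CC[C@]12C[C@H](C=COC)C(C)(C)[C@@](C(=O)c3ccccc3)(C2=O)C(=O)C(CC=C(C)C)=C1O
F8 | step 7 | C7-endo 2-oxoethyl enol | CC(C)=CC[C@]12C[C@H](CC=O)C(C)(C)[C@@](C(=O)c3ccccc3)(C2=O)C(=O)C(CC=C(C)C)=C1O
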